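**Retrosynthetic overview**
1. Feature: in the single benzene ring, the neighbouring atoms C3(H), C2(OH), C1(CO2Me) and C6(icosyl) repeat the substituent pattern of C3, C4, C5 and C6 of a 6-alkyl-4-oxy-2-pyrone-5-carboxylate. Only C4(OMe) and C5(H) lie outside this pattern.
2. The target is traced back to its 2-O-acetate, which is cleaved last. Cutting ring bonds C3–C4 and C5–C6 then gives a 4-acetoxy-6-icosyl-2-pyrone-5-carboxylate as diene and 1,1-dimethoxyethene as the two-carbon piece, with CO2 and one MeOH lost.
3. The acetoxypyrone comes from the 4-hydroxypyrone. Opening the lactone bond O1–C2 gives dimethyl 2-henicosanoyl-3-oxoglutarate, and cutting the acyl–C bond gives dimethyl 3-oxoglutarate plus henicosanoyl chloride (from henicosanoic acid).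
4. Ring order: the pyrone ring is closed first (step 3). The benzene ring is then built from its four carbons (step 5), and the O1–C2 unit of the pyrone leaves as CO2.

Key step: step 5

Remark on the chemistry: the target has no stereocentre. Compound 4 is drawn as the triketo tautomer although it is largely enolised and configurationally labile. The two bridgeheads of transient 8 are racemic and disappear again.

**Step 1**
Reactants: 1 henicosanoic acid
Product: 2 henicosanoyl chloride
Conditions: (COCl)2 (1.3 equiv), DMF (cat.), CH2Cl2, 0 °C to rt; evaporate, use crude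
Reagents that add atoms: oxalyl chloride, O=C(Cl)C(=O)Cl
Why: DMF-catalysed acid chloride formation (Vilsmeier-type activation) is routine for saturated fatty acids, and every by-product leaves as a gas.

**Step 2**
Reactants: 3 dimethyl 3-oxoglutarate (1.1 equiv); 2 henicosanoyl chloride
Product: 4 dimethyl 2-henicosanoyl-3-oxopentanedioate
Conditions: MgCl2 (1.1 equiv), pyridine (2.2 equiv), CH2Cl2, 0 °C; then 2, 0 °C to rt; 1 M HCl work-up
Reagents that add atoms: none
Why: Soft enolisation of the β-keto diester by MgCl2 and pyridine followed by C-acylation (magnesium-mediated crossed Claisen-type acylation) puts the C21 acyl group on one of the two equivalent methylenes, and the more acidic tricarbonyl product stays chelated to magnesium, which holds back O-acylation and a second acylation.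

**Step 3**
Reactants: 4 dimethyl 2-henicosanoyl-3-oxopentanedioate
Product: 5 methyl 4-hydroxy-6-icosyl-2-oxo-2H-pyran-5-carboxylate
Conditions: p-TsOH (0.1 equiv, dried azeotropically), toluene, reflux, condensate passed through 4 Å molecular sieves to remove MeOH
Reagents that add atoms: none
Why: Acid-catalysed enol lactonisation (6-exo-trig attack of the enol oxygen of the long-chain ketone on the distal ester, the classical closure of 3,5-dioxo esters to 4-hydroxy-2-pyrones) is the only closure of reasonable ring size open to 4 under acid, and removal of methanol drives it while the anhydrous medium spares the C5 ester.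

**Step 4**
Reactants: 5 methyl 4-hydroxy-6-icosyl-2-oxo-2H-pyran-5-carboxylate
Product: 6 methyl 4-acetoxy-6-icosyl-2-oxo-2H-pyran-5-carboxylate
Conditions: Ac2O (1.5 equiv), pyridine (2 equiv), CH2Cl2, 0 °C to rt, no DMAP; cold aqueous work-up, crystallisation
Reagents that add atoms: acetic anhydride, CC(=O)OC(C)=O
Why: The 4-hydroxyl of a 2-pyrone is a vinylogous carboxylic acid and is O-acylated quickly by Ac2O and pyridine (kinetic O-acylation), while leaving out nucleophilic catalysts avoids the Fries-type acyl shift to C3.

**Step 5**
Reactants: 6 methyl 4-acetoxy-6-icosyl-2-oxo-2H-pyran-5-carboxylate; 7 1,1-dimethoxyethene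
Product: 10 methyl 2-acetoxy-6-icosyl-4-methoxybenzoate, via bridged lactone 8 (not isolated), via dienyl ketal 9 (not isolated)
Conditions: 7 (4 equiv), toluene, sealed tube (base-washed glass), 110 °C
Reagents that add atoms: none
Why: The LUMO of pyrone 6 is lowered by the C5 ester and the lactone carbonyl and is raised only slightly by the weakly donating acetoxy group, so it combines with the HOMO of ketene acetal 7 in an inverse-electron-demand Diels–Alder reaction across pyrone C3 and C6, strongly asynchronous with the CH2–C6 bond leading. The closest known reaction type is the cycloaddition of coumalates and other ester-bearing 2-pyrones with ketene acetals, which gives alkoxybenzoates after loss of CO2 and alcohol. The new six-membered carbocycle is closed in this intermolecular [4+2] mode (bonds C3–C4 and C5–C6 of the target ring) to give bridged lactone 8, retro-[4+2] extrusion of CO2 then opens the old pyrone ring to dienyl ketal 9, and thermal loss of one methanol across C4–C5 aromatises it. The two bridgehead stereocentres of 8 are racemic, are fixed relative to each other by the bicycle and vanish with the CO2, so no stereocontrol is needed. The selectivity needed is regiochemical: the nucleophilic CH2 of 7 must bond to C6, which is the β-carbon of the C5 acrylate unit and the δ-carbon of the lactone dienoate and should carry the largest LUMO coefficient, so the acetal carbon lands on C3 and the surviving methoxy group ends up para to the ester. Chemoselectivity over attack at the acetyl carbonyl or at C4 rests on neutral, acid-free conditions and on 6 being free of 5 and acetic acid.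

**Step 6**
Reactants: 10 methyl 2-acetoxy-6-icosyl-4-methoxybenzoate
Product: 11 methyl 2-hydroxy-6-icosyl-4-methoxybenzoate (target)
Conditions: K2CO3 (0.2 equiv), MeOH–THF, rt; aq. NH4Cl work-up
Reagents that add atoms: none
Why: Base-catalysed transesterification (Zemplén-type methanolysis) removes the aryl acetate, a far better acyl donor than the doubly ortho-substituted methyl benzoate whose only exchange in methanol is degenerate, and the freed phenol is stabilised by a hydrogen bond to the ester carbonyl.

**Compound list**
1 | henicosanoic acid | CCCCCCCCCCCCCCCCCCCCC(=O)O | starting material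
2 | henicosanoyl chloride | CCCCCCCCCCCCCCCCCCCCC(=O)Cl | intermediate
3 | dimethyl 3-oxoglutarate (dimethyl 3-oxopentanedioate) | COC(=O)CC(=O)CC(=O)OC | starting material
4 | dimethyl 2-henicosanoyl-3-oxopentanedioate (enolised, C2 configurationally labile) | CCCCCCCCCCCCCCCCCCCCC(=O)C(C(=O)OC)C(=O)CC(=O)OC | intermediate
5 | methyl 4-hydroxy-6-icosyl-2-oxo-2H-pyran-5-carboxylate | CCCCCCCCCCCCCCCCCCCCC1=C(C(=O)OC)C(O)=CC(=O)O1 | intermediate
6 | methyl 4-acetoxy-6-icosyl-2-oxo-2H-pyran-5-carboxylate | CCCCCCCCCCCCCCCCCCCCC1=C(C(=O)OC)C(OC(C)=O)=CC(=O)O1 | intermediate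
7 | 1,1-dimethoxyethene | C=C(OC)OC | starting material
8 | methyl 5-acetoxy-1-icosyl-8,8-dimethoxy-3-oxo-2-oxabicyclo[2.2.2]oct-5-ene-6-carboxylate (bridged lactone; racemic, one enantiomer drawn, bridgeheads fixed by the bicycle; not isolated) | CCCCCCCCCCCCCCCCCCCC[C@@]12CC(OC)(OC)[C@@H](C(=O)O1)C(OC(C)=O)=C2C(=O)OC | intermediate
9 | methyl 6-acetoxy-2-icosyl-4,4-dimethoxycyclohexa-1,5-diene-1-carboxylate (dienyl ketal; not isolated) | CCCCCCCCCCCCCCCCCCCCC1=C(C(=O)OC)C(OC(C)=O)=CC(OC)(OC)C1 | intermediate
10 | methyl 2-acetoxy-6-icosyl-4-methoxybenzoate | CCCCCCCCCCCCCCCCCCCCc1cc(OC)cc(OC(C)=O)c1C(=O)OC | intermediate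
11 | methyl 2-hydroxy-6-icosyl-4-methoxybenzoate | CCCCCCCCCCCCCCCCCCCCc1cc(OC)cc(O)c1C(=O)OC | target

Total step count: 6
Longest linear sequence: 6 steps (1 → 2 → 4 → 5 → 6 → 10 → 11)

**Steps most likely to fail**

**Step 5.**
- Failure mode: the cycloaddition must build a fully substituted bridgehead at the icosyl-bearing C6 and may be slow. Acetyl transfer from the vinylogous anhydride 6 to the ketene acetal or to the liberated methanol could then use up the partners first. So could addition–elimination at C4 or polymerisation of 7.
- Fallback (sets out from 1, comes back at 11): the benzene ring is made from an open chain instead of from a pyrone. Acid 1 is esterified (MeOH, cat. H2SO4, reflux, Fischer esterification) to methyl henicosanoate F1. The trianion of commercial methyl 3,5-dioxohexanoate (lithium diisopropylamide, THF, −78 to 0 °C) is acylated at its terminal carbon by F1 (Claisen condensation) to give methyl 3,5,7-trioxoheptacosanoate F2. Buffered intramolecular aldol condensation of C2 onto the C7 ketone (NaOAc, MeOH), followed by enolisation, gives methyl 2,4-dihydroxy-6-icosylbenzoate F3. MeI (1 equiv) and K2CO3 in acetone methylate only the free 4-hydroxyl, because the 2-hydroxyl is hydrogen-bonded to the ester, and this delivers 11.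

**Step 3.**
- Failure mode: retro-Claisen loss of the henicosanoyl group to the methanol released, or hydrolysis and decarboxylation of the ester that must stay at C5, could outrun ring closure.
- Fallback (sets out from 2, comes back at 5, and also bypasses step 2): the pyrone is assembled by a three-plus-three cyclocondensation. Chloride 2 acylates Meldrum's acid (pyridine, CH2Cl2, 0 °C) to give 5-(1-hydroxyhenicosylidene)-2,2-dimethyl-1,3-dioxane-4,6-dione F4. Refluxing methanol converts F4 into methyl 3-oxotricosanoate F5. Malonyl dichloride (CH2Cl2, rt to 40 °C) then acylates the active methylene of F5 on carbon and its enol on oxygen, closing 5 directly.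

**Step 4.**
- Failure mode: migration of the acetyl group from oxygen to C3, or hydrolytic loss of the reactive enol acetate during isolation, would leave an acidic pyrone that destroys the ketene acetal.
- Fallback (sets out from 5, comes back at 11): the acyl block is replaced by a methyl ether, and the two ethers are told apart at the end. Compound 5 is methylated (Me2SO4, K2CO3, acetone, reflux) to methyl 6-icosyl-4-methoxy-2-oxo-2H-pyran-5-carboxylate F6. Heating F6 with 7 (xylene, sealed tube, 140 °C) leads through methyl 1-icosyl-5,8,8-trimethoxy-3-oxo-2-oxabicyclo[2.2.2]oct-5-ene-6-carboxylate F7 and methyl 2-icosyl-4,4,6-trimethoxycyclohexa-1,5-diene-1-carboxylate F8 to methyl 2-icosyl-4,6-dimethoxybenzoate F9. BCl3 (CH2Cl2, −78 to 0 °C) cleaves only the methoxy group ortho to the ester, by chelation to the carbonyl, and gives 11.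

**Further compounds**
F1 | step 5 | methyl henicosanoate | CCCCCCCCCCCCCCCCCCCCC(=O)OC
F2 | step 5 | methyl 3,5,7-trioxoheptacosanoate | CCCCCCCCCCCCCCCCCCCCC(=O)CC(=O)CC(=O)CC(=O)OC
F3 | step 5 | methyl 2,4-dihydroxy-6-icosylbenzoate | CCCCCCCCCCCCCCCCCCCCc1cc(O)cc(O)c1C(=O)OC
F4 | step 3 | 5-(1-hydroxyhenicosylidene)-2,2-dimethyl-1,3-dioxane-4,6-dione | CCCCCCCCCCCCCCCCCCCCC(O)=C1C(=O)OC(C)(C)OC1=O
F5 | step 3 | methyl 3-oxotricosanoate | CCCCCCCCCCCCCCCCCCCCC(=O)CC(=O)OC
F6 | step 4 | methyl 6-icosyl-4-methoxy-2-oxo-2H-pyran-5-carboxylate | CCCCCCCCCCCCCCCCCCCCC1=C(C(=O)OC)C(OC)=CC(=O)O1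
F7 | step 4 | methyl 1-icosyl-5,8,8-trimethoxy-3-oxo-2-oxabicyclo[2.2.2]oct-5-ene-6-carboxylate (racemic, one enantiomer drawn) | CCCCCCCCCCCCCCCCCCCC[C@@]12CC(OC)(OC)[C@@H](C(=O)O1)C(OC)=C2C(=O)OC
F8 | step 4 | methyl 2-icosyl-4,4,6-trimethoxycyclohexa-1,5-diene-1-carboxylate | CCCCCCCCCCCCCCCCCCCCC1=C(C(=O)OC)C(OC)=CC(OC)(OC)C1
F9 | step 4 | methyl 2-icosyl-4,6-dimethoxybenzoate | CCCCCCCCCCCCCCCCCCCCc1cc(OC)cc(OC)c1C(=O)OC
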